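**Plan**
1. Retrosynthetic cuts: the O–Si bond at C6. Then the side-chain σ-bond C2′–C3′ (a CH2 joined to the H-bearing end of the E-C3′=C4′ alkene), which gives (S)-2-vinyl-2H-chromene 12 and E-alkenyl iodide 23. In 12, C3=C4 goes back to the chroman and the allylic O1–C2 bond is opened. In 23, C5′–C6′ is cut (allyl bromide plus alkyne), and the alkyne goes back to a geraniol epoxide.
2. Enabling feature: C2 of the pyran ring is quaternary (O1, CH3, C3=C4, C1′). C1′=C2′ can therefore be carried as a vinyl group that has no allylic hydrogen, is the only monosubstituted alkene, and takes boron at C2′, γ to O1. C3′ bears H and can hold iodine with fixed E geometry.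
3. Right half, forward: arene 1 → o-vinylphenol 4 → Z-allyl carbonate 10. The pyran ring closes at O1–C2 by asymmetric allylic etherification, which creates C2 and the vinyl handle together. DDQ then installs C3=C4.
4. Left half, forward: geraniol → epoxy alcohol → epoxy chloride → (S)-alkynol 16 → copper-catalysed allylation with the C4 linchpin 20 → trans-hydroalumination to the skipped diene 23.
5. Union and end: one-flask hydroboration/B-alkyl Suzuki–Miyaura coupling of 12 with 23, then fluoride.
6. Stereochemistry: C2 comes from the chiral Pd ligand. C8′ comes from the Sharpless epoxidation, and its C–O bond is never broken afterwards. E-C3′=C4′ comes from syn-carboalumination and E-C6′=C7′ from trans-hydroalumination. The two centres are too far apart for relay, so each half is made enantioenriched on its own.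

Key step: step 16

Remark: side-chain atoms are numbered C1′ (on C2) to C13′.
Assumption: for the Z-carbonate 10 the (S,S)-ligand is taken to give (R)-11. If correlation of 11 shows the opposite sense, the equally available (R,R)-ligand is used and nothing else changes.

Step 1
Reactants: 1 2-methylhydroquinone
Product: 2 2-methyl-4-(triisopropylsilyloxy)phenol
Conditions: TIPSCl (1.0 equiv), imidazole, DMF, 0 °C
Reagents that add atoms: triisopropylsilyl chloride, CC(C)[Si](Cl)(C(C)C)C(C)C
Why: In this phenol silylation with a bulky chlorosilane, the C4–OH has no ortho substituent and should react ahead of the C1–OH flanked by the methyl group, so the oxygen that becomes O1 stays free.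

Step 2
Reactants: 2 2-methyl-4-(triisopropylsilyloxy)phenol
Product: 3 2-hydroxy-3-methyl-5-(triisopropylsilyloxy)benzaldehyde
Conditions: MgCl2, Et3N, (CH2O)n, MeCN, reflux; then 1 M HCl
Reagents that add atoms: paraformaldehyde (as formaldehyde), C=O
Why: The magnesium-phenoxide-directed ortho-formylation (Casnati–Skattebøl reaction) delivers formaldehyde only ortho to the free OH, where C6 is the single open position, and a second formaldehyde accepts the hydride.

Step 3
Reactants: 3 2-hydroxy-3-methyl-5-(triisopropylsilyloxy)benzaldehyde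
Product: 4 2-methyl-4-(triisopropylsilyloxy)-6-vinylphenol
Conditions: Ph3PCH3Br, KOtBu (2.3 equiv each), THF, 0 °C → rt
Reagents that add atoms: methyltriphenylphosphonium bromide, C[P+](c1ccccc1)(c1ccccc1)c1ccccc1.[Br-]
Why: In this Wittig methylenation one equivalent of base is spent on the phenol and the phenoxide aldehyde still olefinates, as is usual for salicylaldehydes.

Step 4
Reactants: 5 but-2-yn-1-ol
Product: 7 (Z)-3-iodobut-2-en-1-ol, via oxaaluminacycle 6 (not isolated)
Conditions: Red-Al, THF, 0 °C → rt; then I2, THF, −78 °C → 0 °C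
Reagents that add atoms: iodine, II; Red-Al, COCCO[AlH2-]OCCOC.[Na+] (its aluminium and alkoxides are held only in 6)
Why: Hydroxyl-directed trans-hydroalumination of the propargylic alcohol puts aluminium on C3 in a five-membered chelate, and iodinolysis with retention fixes iodine cis to CH2OH.

Step 5
Reactants: 4 2-methyl-4-(triisopropylsilyloxy)-6-vinylphenol; 7 (Z)-3-iodobut-2-en-1-ol
Product: 9 2-[(Z)-5-hydroxy-3-methylpent-3-en-1-yl]-6-methyl-4-(triisopropylsilyloxy)phenol, via bis(9-BBN) adduct 8 (not isolated)
Conditions: 9-BBN (2.2 equiv), THF, rt; then 7, Pd(dppf)Cl2·CH2Cl2 (5 mol %), 3 M aq K3PO4, DMF, rt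
Reagents that add atoms: 9-BBN, B1C2CCCC1CCC2 (boron and its ring are held only in 8; 9 keeps only the hydrogen)
Why: In this B-alkyl Suzuki–Miyaura coupling 9-BBN first borylates the phenol OH and then adds anti-Markovnikov to the styrene, and the coupling proceeds with retention, so the Z geometry of 7 is carried into 9.

Step 6
Reactants: 9 2-[(Z)-5-hydroxy-3-methylpent-3-en-1-yl]-6-methyl-4-(triisopropylsilyloxy)phenol
Product: 10 (Z)-5-[2-hydroxy-3-methyl-5-(triisopropylsilyloxy)phenyl]-3-methylpent-2-en-1-yl methyl carbonate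
Conditions: ClCO2Me (1.1 equiv), pyridine, CH2Cl2, −20 → 0 °C
Reagents that add atoms: methyl chloroformate, COC(=O)Cl
Why: In this chemoselective O-acylation the primary allylic alcohol should outrun the 2,6-dialkyl-substituted phenol, which pyridine does not deprotonate.

Step 7
Reactants: 10 (Z)-5-[2-hydroxy-3-methyl-5-(triisopropylsilyloxy)phenyl]-3-methylpent-2-en-1-yl methyl carbonate
Product: 11 (R)-2,8-dimethyl-6-(triisopropylsilyloxy)-2-vinylchroman
Conditions: Pd2(dba)3·CHCl3 (2 mol %), (S,S)-DACH-phenyl ligand {N,N′-[(1S,2S)-cyclohexane-1,2-diyl]bis[2-(diphenylphosphino)benzamide]} (6 mol %), AcOH (1 equiv), CH2Cl2, rt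
Reagents that add atoms: none
Why: In this intramolecular Tsuji–Trost asymmetric allylic etherification, ionisation gives a π-allyl-Pd whose faces equilibrate through the CH2 terminus under the acetic acid buffer, the phenol closes the six-membered ring in 6-exo fashion at the more substituted terminus, and the chiral pocket of the ligand selects the faster-cyclising diastereomer and thereby sets C2.

Step 8
Reactants: 11 (R)-2,8-dimethyl-6-(triisopropylsilyloxy)-2-vinylchroman
Product: 12 (S)-2,8-dimethyl-6-(triisopropylsilyloxy)-2-vinyl-2H-chromene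
Conditions: DDQ (1.3 equiv), dry toluene, 80 °C, dark
Reagents that add atoms: none
Why: In this DDQ dehydrogenation of an electron-rich chroman, hydride leaves the benzylic C4 (cation stabilised by O1 through C8a) and a proton leaves C3, while C2 has no hydrogen and keeps its geometry (the descriptor changes only because C3 now outranks vinyl).

Step 9
Reactants: 13 geraniol
Product: 14 (2S,3S)-2,3-epoxygeraniol
Conditions: Ti(OiPr)4 (5 mol %), L-(+)-DET (7 mol %), t-BuOOH, 4 Å MS, CH2Cl2, −20 °C
Reagents that add atoms: tert-butyl hydroperoxide, CC(C)(C)OO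
Why: In the Sharpless asymmetric epoxidation only the allylic alkene binds to titanium through the OH, and the L-(+)-tartrate delivers oxygen to the face that gives (2S,3S), which sets the future C8′.

Step 10
Reactants: 14 (2S,3S)-2,3-epoxygeraniol
Product: 15 (2R,3S)-1-chloro-2,3-epoxy-3,7-dimethyloct-6-ene
Conditions: PPh3, CCl4, NaHCO3, reflux
Reagents that add atoms: carbon tetrachloride, ClC(Cl)(Cl)Cl
Why: The Appel chlorination of the primary alcohol runs under neutral conditions that leave the epoxide closed, and the C2 descriptor changes only through CIP ranking.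

Step 11
Reactants: 15 (2R,3S)-1-chloro-2,3-epoxy-3,7-dimethyloct-6-ene
Product: 16 (S)-3,7-dimethyloct-6-en-1-yn-3-ol
Conditions: n-BuLi (3.3 equiv), THF, −40 °C; aq NH4Cl
Reagents that add atoms: none
Why: In this base-induced double elimination of a 2,3-epoxy chloride, deprotonation at C1 opens the epoxide at C2–O, loss of HCl then gives the alkyne, and the C3–O bond and its configuration are untouched.

Step 12
Reactants: 17 propargyl alcohol
Product: 19 (E)-3-iodo-2-methylprop-2-en-1-ol, via alkenylalane 18 (not isolated)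
Conditions: Me3Al (3 equiv), Cp2ZrCl2 (25 mol %), CH2Cl2, 0 °C → rt; then I2, THF, −30 °C; aq K2CO3
Reagents that add atoms: trimethylaluminium, C[Al](C)C; iodine, II
Why: Negishi zirconium-catalysed carboalumination adds CH3 (internal carbon) and Al (terminal carbon) syn across the alkyne, and iodinolysis with retention places iodine cis to CH3, that is E.

Step 13
Reactants: 19 (E)-3-iodo-2-methylprop-2-en-1-ol
Product: 20 (E)-3-bromo-1-iodo-2-methylprop-1-ene
Conditions: CBr4, PPh3, CH2Cl2, 0 °C
Reagents that add atoms: carbon tetrabromide, BrC(Br)(Br)Br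
Why: The Appel bromination of the primary allylic alcohol leaves the alkenyl iodide and its geometry untouched.

Step 14
Reactants: 16 (S)-3,7-dimethyloct-6-en-1-yn-3-ol; 20 (E)-3-bromo-1-iodo-2-methylprop-1-ene
Product: 21 (1E,6S)-1-iodo-2,6,10-trimethylundeca-1,9-dien-4-yn-6-ol
Conditions: CuI (10 mol %), n-Bu4NBr (10 mol %), K2CO3, DMF, rt
Reagents that add atoms: none
Why: In this copper-catalysed coupling of a terminal alkyne with an allylic halide, the copper acetylide displaces the primary bromide at CH2, and the alkenyl iodide is inert at room temperature without palladium.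

Step 15
Reactants: 21 (1E,6S)-1-iodo-2,6,10-trimethylundeca-1,9-dien-4-yn-6-ol
Product: 23 (1E,4E,6S)-1-iodo-2,6,10-trimethylundeca-1,4,9-trien-6-ol, via oxaaluminacycle 22 (not isolated)
Conditions: Red-Al (3 equiv), THF, 0 °C → rt; aq Rochelle salt
Reagents that add atoms: Red-Al, COCCO[AlH2-]OCCOC.[Na+] (its aluminium and alkoxides are held only in 22; 23 keeps only hydrogen)
Why: In the hydroxyl-directed trans-hydroalumination of the propargylic alcohol, the alkoxide-bound hydride goes to C5, aluminium goes to C4 in a five-membered ring, and protonolysis with retention gives the E-alkene of the skipped diene.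

Step 16
Reactants: 12 (S)-2,8-dimethyl-6-(triisopropylsilyloxy)-2-vinyl-2H-chromene; 23 (1E,4E,6S)-1-iodo-2,6,10-trimethylundeca-1,4,9-trien-6-ol
Product: 25 (2S)-2-[(3E,6E,8S)-8-hydroxy-4,8,12-trimethyltrideca-3,6,11-trien-1-yl]-2,8-dimethyl-6-(triisopropylsilyloxy)-2H-chromene, via B-alkyl-9-BBN 24 (not isolated)
Conditions: 9-BBN (1.1 equiv), THF, 0 °C → rt; then 23, Pd(dppf)Cl2·CH2Cl2 (5 mol %), AsPh3 (10 mol %), Cs2CO3, DMF/H2O, rt, Ar, dark
Reagents that add atoms: 9-BBN, B1C2CCCC1CCC2 (boron and its ring are held only in 24; 25 keeps only the hydrogen)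
Why: 9-BBN adds B–H across the C1′=C2′ vinyl group of 12 with boron on the terminal C2′; aqueous carbonate turns borane 24 into a hydroxyborate that hands this primary alkyl group to the alkenyl–Pd(II) iodide formed by oxidative addition of 23, and reductive elimination makes the C2′–C3′ bond. The closest known reaction type is the one-flask hydroboration/B-alkyl Suzuki–Miyaura coupling of 2-vinylchromans and other neopentyl-type vinyl groups with E-2-methyl-1-iodoalkenes. No ring is closed and no stereocentre is made: C2 and C8′ are spectators, and since oxidative addition, transmetalation and reductive elimination all go with retention at the sp2 carbon, the E geometry of C3′=C4′ is taken over from 23. The selectivity needed is hydroboration of one alkene only: the vinyl group is the sole monosubstituted alkene, the ring alkene C3=C4 is cis-disubstituted, aryl-conjugated and next to the quaternary C2 and should react far more slowly with the bulky dialkylborane, and the three alkenes of 23 never meet B–H because the aqueous base destroys any excess before 23 goes in. Quaternary C2 also rules out alkene migration and keeps boron γ (not β) to O1 so that no boron–oxygen elimination can occur, and the wide-bite-angle dppf ligand favours reductive elimination over β-hydride loss from the C2′–Pd alkyl. The free tertiary allylic alcohol is not ionised by Pd(0) in basic medium, room temperature and darkness guard the skipped diene and the photolabile C2–O1 bond, and any loss of the aryl silyl ether only anticipates step 17.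

Step 17
Reactants: 25 (2S)-2-[(3E,6E,8S)-8-hydroxy-4,8,12-trimethyltrideca-3,6,11-trien-1-yl]-2,8-dimethyl-6-(triisopropylsilyloxy)-2H-chromene
Product: 26 (2S)-2-[(3E,6E,8S)-8-hydroxy-4,8,12-trimethyltrideca-3,6,11-trien-1-yl]-2,8-dimethyl-2H-chromen-6-ol
Conditions: TBAF, AcOH (1:1), THF, 0 °C, Ar, dark
Reagents that add atoms: none
Why: Fluoride cleaves the aryl silyl ether, and the acetic acid buffer protonates the oxidation-prone phenoxide at once while being too weak to ionise the tertiary allylic alcohol.

**Compound list**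
1 | 2-methylhydroquinone | Cc1cc(O)ccc1O | starting material
2 | 2-methyl-4-(triisopropylsilyloxy)phenol | Cc1cc(O[Si](C(C)C)(C(C)C)C(C)C)ccc1O | intermediate
3 | 2-hydroxy-3-methyl-5-(triisopropylsilyloxy)benzaldehyde | Cc1cc(O[Si](C(C)C)(C(C)C)C(C)C)cc(C=O)c1O | intermediate
4 | 2-methyl-4-(triisopropylsilyloxy)-6-vinylphenol | Cc1cc(O[Si](C(C)C)(C(C)C)C(C)C)cc(C=C)c1O | intermediate
5 | but-2-yn-1-ol | CC#CCO | starting material
6 | sodium oxaaluminacycle from 5 and Red-Al (Al on C3, not isolated) | CC1=CCO[Al-]1(OCCOC)OCCOC.[Na+] | intermediate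
7 | (Z)-3-iodobut-2-en-1-ol | C/C(I)=C/CO | intermediate
8 | O,C-bis(9-BBN) adduct of 4 (aryl borinate and primary alkylborane, not isolated) | Cc1cc(O[Si](C(C)C)(C(C)C)C(C)C)cc(CCB2C3CCCC2CCC3)c1OB1C2CCCC1CCC2 | intermediate
9 | 2-[(Z)-5-hydroxy-3-methylpent-3-en-1-yl]-6-methyl-4-(triisopropylsilyloxy)phenol | Cc1cc(O[Si](C(C)C)(C(C)C)C(C)C)cc(CC/C(C)=C\CO)c1O | intermediate
10 | (Z)-5-[2-hydroxy-3-methyl-5-(triisopropylsilyloxy)phenyl]-3-methylpent-2-en-1-yl methyl carbonate | Cc1cc(O[Si](C(C)C)(C(C)C)C(C)C)cc(CC/C(C)=C\COC(=O)OC)c1O | intermediate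
11 | (R)-2,8-dimethyl-6-(triisopropylsilyloxy)-2-vinylchroman | C=C[C@@]1(C)CCc2cc(O[Si](C(C)C)(C(C)C)C(C)C)cc(C)c2O1 | intermediate
12 | (S)-2,8-dimethyl-6-(triisopropylsilyloxy)-2-vinyl-2H-chromene | C=C[C@@]1(C)C=Cc2cc(O[Si](C(C)C)(C(C)C)C(C)C)cc(C)c2O1 | intermediate
13 | geraniol | CC(C)=CCC/C(C)=C/CO | starting material
14 | (2S,3S)-2,3-epoxygeraniol | CC(C)=CCC[C@]1(C)O[C@H]1CO | intermediate
15 | (2R,3S)-1-chloro-2,3-epoxy-3,7-dimethyloct-6-ene | CC(C)=CCC[C@]1(C)O[C@H]1CCl | intermediate
16 | (S)-3,7-dimethyloct-6-en-1-yn-3-ol | CC(C)=CCC[C@](C)(O)C#C | intermediate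
17 | propargyl alcohol | C#CCO | starting material
18 | (E)-alkenyl(dimethyl)alane O-dimethylaluminium alkoxide from 17 (not isolated) | C[Al](C)OC/C(C)=C/[Al](C)C | intermediate
19 | (E)-3-iodo-2-methylprop-2-en-1-ol | OC/C(C)=C/I | intermediate
20 | (E)-3-bromo-1-iodo-2-methylprop-1-ene | BrC/C(C)=C/I | intermediate
21 | (1E,6S)-1-iodo-2,6,10-trimethylundeca-1,9-dien-4-yn-6-ol | CC(C)=CCC[C@](C)(O)C#CC/C(C)=C/I | intermediate
22 | sodium oxaaluminacycle from 21 and Red-Al (Al on C4, not isolated) | CC(C)=CCC[C@@]1(C)C=C(C/C(C)=C/I)[Al-](OCCOC)(OCCOC)O1.[Na+] | intermediate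
23 | (1E,4E,6S)-1-iodo-2,6,10-trimethylundeca-1,4,9-trien-6-ol | CC(C)=CCC[C@](C)(O)/C=C/C/C(C)=C/I | intermediate
24 | B-{2-[(2S)-2,8-dimethyl-6-(triisopropylsilyloxy)-2H-chromen-2-yl]ethyl}-9-BBN (not isolated) | B1(CC[C@@]2(C)C=Cc3cc(O[Si](C(C)C)(C(C)C)C(C)C)cc(C)c3O2)C2CCCC1CCC2 | intermediate
25 | (2S)-2-[(3E,6E,8S)-8-hydroxy-4,8,12-trimethyltrideca-3,6,11-trien-1-yl]-2,8-dimethyl-6-(triisopropylsilyloxy)-2H-chromene | CC(C)=CCC[C@](C)(O)/C=C/C/C(C)=C/CC[C@@]1(C)C=Cc2cc(O[Si](C(C)C)(C(C)C)C(C)C)cc(C)c2O1 | intermediate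
26 | (2S)-2-[(3E,6E,8S)-8-hydroxy-4,8,12-trimethyltrideca-3,6,11-trien-1-yl]-2,8-dimethyl-2H-chromen-6-ol (CNP0155965.1) | CC(C)=CCC[C@](C)(O)/C=C/C/C(C)=C/CC[C@@]1(C)C=Cc2cc(O)cc(C)c2O1 | target

Total step count: 17.
Longest linear sequence: 9 steps (1, 2, 3, 5, 6, 7, 8, 16, 17). The left half reaches the union in 5 linear steps (9, 10, 11, 14, 15).

**Steps most likely to fail**

Step 16. The alkyl group may transfer from boron to palladium too slowly. Loss of iodine from 23, base-induced cleavage of the aryl silyl ether and Pd–H migration within the skipped diene would then compete. The fallback is a base-free Negishi alkyl–alkenyl coupling that sets out from 12 and 23 and returns at 26.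
- 12 is hydroborated to 24 as before, but the borane is oxidised (NaBO3·4H2O) to the primary alcohol 2-[(2S)-2,8-dimethyl-6-(triisopropylsilyloxy)-2H-chromen-2-yl]ethanol F1.
- I2/PPh3/imidazole converts it into the primary iodide (2S)-2-(2-iodoethyl)-2,8-dimethyl-6-(triisopropylsilyloxy)-2H-chromene F2.
- Zinc dust/LiCl in THF gives the alkylzinc iodide F3.
- 23 is capped with TESOTf/2,6-lutidine as its triethylsilyl ether F4.
- Pd(dppf)Cl2 in THF at rt joins F3 and F4 to the bis-silyl ether F5, and TBAF removes both silyl groups to give 26.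

Step 15. The alkenyl iodide may be reduced by the aluminium hydride, or the skipped enyne may isomerise under base towards an allene, before the directed hydroalumination is complete. The fallback installs iodine only after the reduction. It sets out from 16 and returns at 23.
- 16 is coupled (CuI, K2CO3, DMF) with 3-bromo-1-(trimethylsilyl)propyne to the skipped diynol (6S)-6,10-dimethyl-1-(trimethylsilyl)undec-9-ene-1,4-diyn-6-ol F6.
- Red-Al reduces only the alkyne next to the carbinol, through the oxaaluminacycle F7, to the silylated E-enynol F8.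
- K2CO3/MeOH frees the terminal enynol (4E,6S)-6,10-dimethylundeca-4,9-dien-1-yn-6-ol F9.
- Zirconium-catalysed methylalumination gives the alkenylalane F10, whose iodinolysis gives 23.

Step 8. The electron-rich silyl hydroquinone ether may be over-oxidised (oxidative desilylation towards a quinone). Hydride abstraction may also be incomplete, or the configuration at C2 may erode through thermal oxa-6π ring opening at the temperature required. The fallback oxidises the free p-alkoxyphenol instead, which should react through its phenoxonium ion at room temperature. It sets out from 11 and returns at 12.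
- TBAF converts 11 into (R)-2,8-dimethyl-2-vinylchroman-6-ol F11.
- DDQ in toluene at rt gives (S)-2,8-dimethyl-2-vinyl-2H-chromen-6-ol F12.
- TIPSCl/imidazole returns 12.

**Further compounds**
F1 | step 16 | 2-[(2S)-2,8-dimethyl-6-(triisopropylsilyloxy)-2H-chromen-2-yl]ethanol | OCC[C@@]1(C)C=Cc2cc(O[Si](C(C)C)(C(C)C)C(C)C)cc(C)c2O1
F2 | step 16 | (2S)-2-(2-iodoethyl)-2,8-dimethyl-6-(triisopropylsilyloxy)-2H-chromene | ICC[C@@]1(C)C=Cc2cc(O[Si](C(C)C)(C(C)C)C(C)C)cc(C)c2O1
F3 | step 16 | {2-[(2S)-2,8-dimethyl-6-(triisopropylsilyloxy)-2H-chromen-2-yl]ethyl}zinc iodide | I[Zn]CC[C@@]1(C)C=Cc2cc(O[Si](C(C)C)(C(C)C)C(C)C)cc(C)c2O1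
F4 | step 16 | triethylsilyl ether of 23 | CC(C)=CCC[C@](C)(O[Si](CC)(CC)CC)/C=C/C/C(C)=C/I
F5 | step 16 | 8′-O-triethylsilyl-6-O-triisopropylsilyl derivative of 26 | CC(C)=CCC[C@](C)(O[Si](CC)(CC)CC)/C=C/C/C(C)=C/CC[C@@]1(C)C=Cc2cc(O[Si](C(C)C)(C(C)C)C(C)C)cc(C)c2O1
F6 | step 15 | (6S)-6,10-dimethyl-1-(trimethylsilyl)undec-9-ene-1,4-diyn-6-ol | CC(C)=CCC[C@](C)(O)C#CCC#C[Si](C)(C)C
F7 | step 15 | sodium oxaaluminacycle from F6 and Red-Al | CC(C)=CCC[C@@]1(C)C=C(CC#C[Si](C)(C)C)[Al-](OCCOC)(OCCOC)O1.[Na+]
F8 | step 15 | (4E,6S)-6,10-dimethyl-1-(trimethylsilyl)undeca-4,9-dien-1-yn-6-ol | CC(C)=CCC[C@](C)(O)/C=C/CC#C[Si](C)(C)C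
F9 | step 15 | (4E,6S)-6,10-dimethylundeca-4,9-dien-1-yn-6-ol | CC(C)=CCC[C@](C)(O)/C=C/CC#C
F10 | step 15 | (E)-alkenyl(dimethyl)alane O-dimethylaluminium alkoxide from F9 | CC(C)=CCC[C@](C)(O[Al](C)C)/C=C/C/C(C)=C/[Al](C)C
F11 | step 8 | (R)-2,8-dimethyl-2-vinylchroman-6-ol | C=C[C@@]1(C)CCc2cc(O)cc(C)c2O1
F12 | step 8 | (S)-2,8-dimethyl-2-vinyl-2H-chromen-6-ol | C=C[C@@]1(C)C=Cc2cc(O)cc(C)c2O1
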